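1. The leftover is what I reckon with: the catalyst that remains once the impurity has taken its own amount, 67.7% of the charge in this flask.

the same everywhere: starting material 0.50 M; free catalyst 3.1 mM
- violet: second substrate 0.25 M; impurity 0.67 mM; run made earlier
- blue: second substrate 0.25 M; impurity 1.5 mM; run made earlier
- amber: second substrate 0.50 M; impurity 1 mM; run made earlier
- flask: second substrate 0.250 M; impurity 1.0 mM

- violet (time / min: target / %, starting material / %): 20.0: 15, 88; 40.0: 25, 74; 60.0: 34, 65; 80.0: 38, 62; 90.0: 43, 61
- blue (time / min: target / %, starting material / %): 20.0: 8, 88; 40.0: 17, 85; 60.0: 22, 77; 80.0: 28, 71; 90.0: 29, 74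
- amber (time / min: target / %, starting material / %): 8.00: 5, 93; 25.0: 13, 86; 40.0: 17, 84; 60.0: 25, 77; 90.0: 26, 74

(standard deviation of a reading: 2 percentage points)

- no earlier run changes the charge of free catalyst; that part of a forecast is a guess

* factor on the rate of making target when 10% of the starting material are converted if second substrate is charged twice over
* factor on the rate when 10% of the starting material are converted if free catalyst is charged at 15 mM instead

2. Does the rate follow that leftover? Up to 40.0 min, the violet run's mean rate over the blue run's reads 1.47, and the ratio of their leftovers is 1.52, so I take the rate as proportional to the leftover.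

3. Start: the violet run makes 0.00750 min⁻¹ of the charge over its first reading. Scaled by leftover, I put this flask's early rate at 0.00648 min⁻¹ and its 10% conversion near 15.4 min.

4. Slowing: late in the violet run the rate reads 0.00300 min⁻¹. That gives the rate life, the time in which the rate falls by the factor e, 70.9 min, read with the fall of starting material lumped in. Taking that violet reading over to this flask, I reckon that by 15.4 min it keeps a factor 0.805. Summed to the end, I expect target near 45.9% of the charge.

5. My numbers: the amber run's early rate, 0.00520 min⁻¹, over 0.00648 min⁻¹ gives dbl 0.802. At 15 mM the leftover grows by a factor 6.67; with the rate life taken as unchanged, I reckon 10% comes sooner, with less slowing built up. My ratio is 8.02, a guess, since no run changes the catalyst.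

6. The forecast says dbl 0.9 (0.65 to 1.25), reasoning “the order in second substrate is about zero”, and ratio 6 (2.5 to 8.5). My dbl is lower and my ratio higher.

7. The flask gives dbl 0.694 and ratio 7.72.

    catalyst intermediate A → free catalyst + target (k = 11.0 min⁻¹)
    starting material + free catalyst ⇌ catalyst intermediate A (K = 4.80 M⁻¹, k = 6.60 M⁻¹ min⁻¹)
    free catalyst + impurity → spent catalyst A (k = 2700 M⁻¹ min⁻¹)
    second substrate + free catalyst → spent catalyst B (k = 0.0720 M⁻¹ min⁻¹)
    second substrate + free catalyst ⇌ catalyst intermediate B (K = 1.50 M⁻¹, k = 3.40 M⁻¹ min⁻¹)
    catalyst intermediate B → free catalyst + second product (k = 0.780 min⁻¹)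

At 0.200 h, close to the 0.234 h at which 10% is converted, this flask holds spent catalyst A at 32.3% and spent catalyst B at 8.95% of the catalyst charged. Now I carry the rate life to 2.00 h, treating the whole slowing as loss of catalyst. On that treatment it keeps 18.4% of the leftover, which counts 55.2% of the charge as out of work. Spent catalyst B in this flask at that time stands at 51.1%.

The earlier runs and the new flask come from a simulation for substances that don't exist; scatter was added.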